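In the north run the substrate loses more than the target gains: 10.6 % against 6.8 % at 90.0 s. I build the new flask from that gap.

- north: substrate 0.026 M; first nucleophile 1.4 equiv; solid second nucleophile 2 equiv; run made earlier
- flask: substrate 0.026 M; first nucleophile 0.950 equiv; solid second nucleophile 2.00 equiv; time 5.0 min

north run (percent of the substrate charged)

| time / s | target / % | substrate / % |
|---|---|---|
| 10.0 | 0.4 | 99.0 |
| 25.0 | 3.1 | 97.6 |
| 40.0 | 3.3 | 95.1 |
| 60.0 | 4.2 | 92.2 |
| 90.0 | 6.8 | 89.4 |

(readings scatter by 0.5 percentage points)

- at the start none of the solid second nucleophile is in solution

- how much target there is at 5.0 min, in percent of the substrate charged
- the change that raises the amount of target at 5.0 min, in percent of the substrate charged most ("none" if none brings more than 2 percentage points) (winter / noon / dusk / none)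
- amount of target at 5.0 min, in percent of the substrate charged, after noon

- winter: doubling the solubility of the solid second nucleophile, all else as stated
- noon: doubling the amount of first nucleophile, all else as stated
- dusk: doubling the dissolution coefficient of the solid second nucleophile, all else as stated

First, the main step alone. I assume the substrate is lost by a first-order step that needs no nucleophile; north, with its single charge of first nucleophile, does not test this. North then gives 0.00124 /s, so 31.2 % of the substrate goes by 5.0 min. That is the ceiling for target on this assumption.

Now I add one competition. In north, 64.2 % of the lost substrate appears as target; this share is the selectivity, read with the scatter of two readings. I assume first nucleophile competes in proportion to its amount against a loss that ignores it. Then there is a crossing amount, 0.782 equiv, the amount of first nucleophile at which target and the competing loss take equal parts. Above it, capture by first nucleophile leads; below it, the loss leads. The flask's share is 54.8 %, which gives 17.1 % of target. Doubling the first nucleophile gives 22.1 %.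

Then the rest. First nucleophile falls as target forms, so the share slips, and I commit to a little under 17.1 %. North has a single charge of the solid second nucleophile, so I have no gain to reckon for winter or dusk. Noon gains 5 percentage points by my reckoning, above the margin of 2 points, so I choose noon.

The forecast says 14 %, noon and 25 %, reckoning the first step as second-order, unlike mine: “The first step controls the rate, so faster or greater dissolution of the second nucleophile should help little.”

The flask gives 15.5 %, and noon gives 21.0 %, a gain of 5.5 points, more than winter at −1 point or dusk at −0.97 points.

    intermediate → solvolysis product (k = 1.10 /s)
    solid second nucleophile ⇌ second nucleophile, rate k2*(cs2 - [second nucleophile]) while solid is left; crystals form when [second nucleophile] > cs2 (solubility = 14.0 mM, k = 3.50 × 10⁻⁴ /s)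
    second nucleophile + intermediate → other capture product (k = 400 /M/s)
    substrate → intermediate (k = 0.00130 /s)
    first nucleophile + intermediate → target (k = 52.0 /M/s)

At 5.00 min the flask holds 15.5 % target beside 14.4 % solvolysis product and 2.36 % other capture product, with 0.795 equiv of first nucleophile left, close to the crossing I read from north. The same flask left until 20 min has 0.623 equiv left, below that crossing, and its solvolysis product, 34.3 %, stands above its target, 32.7 %, with 12.0 % other capture product besides.

The readings are simulated with made-up constants; the scatter is artificial.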